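The epsilon run leaves a leftover: 12.9% of the starting material still stands at 50.0 h, and I read the set-ups below from that leftover.

| setting | theta | epsilon | eta | gamma | north | south | south-east | east |
|---|---|---|---|---|---|---|---|---|
| starting material | 0.050 M | 0.050 M | 0.050 M | 0.050 M | 0.050 M | 0.050 M | 0.050 M | 0.050 M |
| reagent | 0.95 equiv | 0.47 equiv | 1.9 equiv | 0.95 equiv | 0.950 equiv | 0.950 equiv | 0.950 equiv | 0.950 equiv (fed, over 40.0 h) |
| protic impurity | 0.015 M | 0.015 M | 0.015 M | 0.030 M | 0.0150 M | 0.0150 M | 0.0150 M | 0.0150 M |
| remark | run made earlier | run made earlier | run made earlier | run made earlier | a closed flask charged with all of it at once and left for 50 h | one stirred flow tank at steady state, fed with the mixture as stated, mean residence time 50 h | a single well-mixed tank run continuously and read at steady state, 250 h in it on average | a stirred flask in which reagent is dosed at a steady rate over 40.0 h without added volume, worked up at 50 h |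
| time |  |  |  |  | 50 h |  |  | 50 h |

| run | time / h | target / % | starting material / % |
|---|---|---|---|
| theta | 2.50 | 17.2 | 39.5 |
| theta | 4.00 | 26.3 | 27.2 |
| theta | 6.00 | 34.3 | 18.0 |
| theta | 8.00 | 39.6 | 13.3 |
| theta | 12.0 | 46.0 | 8.3 |
| theta | 20.0 | 50.4 | 3.1 |
| theta | 30.0 | 52.7 | 1.1 |
| epsilon | 3.00 | 10.1 | 54.9 |
| epsilon | 10.0 | 24.4 | 29.8 |
| epsilon | 15.0 | 27.5 | 23.9 |
| epsilon | 25.0 | 29.5 | 18.7 |
| epsilon | 40.0 | 32.0 | 14.0 |
| epsilon | 50.0 | 32.8 | 12.9 |
| epsilon | 60.0 | 32.8 | 12.1 |
| eta | 8.00 | 58.5 | 3.1 |
| eta | 15.0 | 64.5 | 1.0 |
| eta | 25.0 | 66.8 | 0.6 |
| eta | 30.0 | 66.5 | 0 |
| eta | 40.0 | 66.3 | 0 |
| eta | 48.0 | 66.1 | 0.6 |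
| eta | 60.0 | 65.8 | 0.7 |
| gamma | 5.00 | 29.5 | 18.4 |
| gamma | 15.0 | 44.8 | 2.3 |
| gamma | 30.0 | 47.4 | 0 |
| gamma | 40.0 | 46.9 | 0 |
| gamma | 60.0 | 48.0 | 0 |

(scatter of a reading: 0.5 percentage points)

- percentages count the starting material that a species holds: one side product counts as two
- the stated concentrations are those of everything mixed, before any reaction; amounts are the same in each set-up
- steps that have been proposed: starting material + adduct -> side product; adduct -> target; starting material + protic impurity -> quenched substrate; starting material + reagent <-> adduct
- the feed brings no volume worth counting
- the earlier runs were made in a closed, stirred flask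

* the set-up with the highest amount of target at the outlet or at the end, in percent of the starting material put in ("none" if the first two lie within 2 percentage points) (north / south / south-east / east / none)
* amount of target at the outlet or at the end, in percent of the starting material put in, north
* amount of target at the outlet or at the end, in percent of the starting material put in, south
* amount of target at the outlet or at the end, in percent of the starting material put in, south-east
* amount of target at the outlet or at the end, in percent of the starting material put in, east

I keep the books of epsilon, where the reagent, at 0.47 equiv, is the limiting reagent. Target holds 32.8%, and it holds the same at 60.0 h, so I assume that free reagent and adduct stand at zero and book the remaining 14.2% of reagent to side product. Each side product swallows two starting materials, so that entry costs 28.4% of the starting material. With the leftover entered, the books close on 25.9% quenched substrate, less than the 30.0% the protic impurity could take.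

Besides falling back to starting material and reagent, adduct has two forward exits in the proposed steps: to target by itself, and to side product with starting material. So at each moment, side product made per target made equals the standing starting material divided by a crossover level, the level of starting material at which both forward exits run equally. Epsilon's books give a ratio of 0.433. The starting material readings at 3.00 h and 10.0 h, between which target gains 14 percentage points, average 0.0212 M. My rough reading of the crossover level is therefore 0.0489 M.

North starts at 0.050 M, so at first about half of the adduct going forward in north reaches target. At the 5% the forecast expects standing in south-east, the share is 95.1%, so I too put south-east ahead of north.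

The forecast gives 53.5% for north, 47% for south, 64% for south-east and 45% for east, and names south-east: “so side product is suppressed”.

South-east comes out ahead at 70.0%, above the forecast's figure, with south at 55.6%, north at 53.5% and east at 44.3%.

    starting material + adduct → side product (k = 0.00200 /M/s)
    adduct → target (k = 1.10 × 10⁻⁴ /s)
    starting material + protic impurity → quenched substrate (k = 0.00110 /M/s)
    starting material + reagent ⇌ adduct (K = 50.0 /M, k = 0.00270 /M/s)

Starting material stands at 0.00204 M throughout the south-east tank. Divided by the crossover level, that gives 0.0417 side product per target. Counted twice and applied to 70.0% of target, it comes to 5.84%, and the south-east tank delivers 5.19% of side product.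

All runs were generated by integration from invented constants; noise was put on by code.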